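**Assumption (one line):** Carotenoid numbering is used in the explanations (C1–C6 for the trihydroxy ring, primed numbers for the ε ring); racemic α‑ionone is used and its ring CH centre is resolved in step 12; minor Z isomers from the olefinations are expected to be removed or equilibrated to all‑E in the usual way.

## Retrosynthetic overview

1. C40 → two C15 dienals (14 and 20) + C10 bis‑phosphonate 24 by two Horner–Wadsworth–Emmons olefinations (C11'=C12', then C11=C12), then desilylation.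
2. Triol end: C6–C7 bond by acetylide addition to the C6 ketone of 8; 8 by α‑ketol ring expansion of the acetylcyclopentanol 7 (cyclopentane → cyclohexane).
3. Enabling feature: in the trihydroxycyclohexane the tertiary carbinol C5 (OH + CH3) sits next to oxygenated C6, which is flanked by quaternary C1. C5 with its methyl is a former acetyl group on a cyclopentanol whose carbinol carbon becomes C6 when the C4 arm shifts.
4. Stereochemistry: C3 by Cu‑catalysed conjugate borylation; relayed to the cyclopentanol carbinol (1,3‑induction), from there to C5 (suprafacial shift) and to C6 (axial attack).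
5. Ring order: the cyclopentane is bought and enlarged to the cyclohexane in step 5; the ε ring is bought with α‑ionone (C3' by transfer hydrogenation, C6' resolved there).

Key step: step 5

## Route

**Step 1**
Reactants: 1 2,2‑dimethylcyclopentan‑1‑one
Product: 2 5,5‑dimethylcyclopent‑2‑en‑1‑one
Conditions: IBX, DMSO/toluene, 70 °C
Reagents that add atoms: none
Why: IBX α,β‑dehydrogenation of a ketone proceeds through the enol, and only the CH2–CH2 side can enolise because the other α‑carbon is quaternary.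

**Step 2**
Reactants: 2 5,5‑dimethylcyclopent‑2‑en‑1‑one
Product: 4 (4S)‑4‑hydroxy‑2,2‑dimethylcyclopentan‑1‑one, via β‑boryl ketone 3 (not isolated)
Conditions: CuCl (cat.), NaOt‑Bu (cat.), Josiphos‑type bisphosphine (cat., enantiomer chosen for the S product), B2pin2, MeOH, THF, rt; then NaBO3·4H2O, THF/H2O, rt
Reagents that add atoms: bis(pinacolato)diboron CC1(C)OB(OC1(C)C)B1OC(C)(C)C(C)(C)O1; sodium perborate [Na+].[O-]OB=O
Why: Copper(I)‑catalysed enantioselective conjugate borylation of a cyclic enone followed by stereoretentive C–B oxidation, in which the chiral Cu–boryl complex selects the enone face and sets the one catalyst‑derived stereocentre of this ring (S), the gem‑dimethyl group being remote from the β‑carbon.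

**Step 3**
Reactants: 4 (4S)‑4‑hydroxy‑2,2‑dimethylcyclopentan‑1‑one
Product: 5 (4S)‑4‑{[tert‑butyl(dimethyl)silyl]oxy}‑2,2‑dimethylcyclopentan‑1‑one
Conditions: TBSCl, imidazole, DMF, 0 °C → rt
Reagents that add atoms: tert‑butyldimethylsilyl chloride CC(C)(C)[Si](C)(C)Cl
Why: Standard silylation of a secondary alcohol under mild imidazole conditions, which should avoid β‑elimination of the aldol‑type ketol.

**Step 4**
Reactants: 5 (4S)‑4‑{[tert‑butyl(dimethyl)silyl]oxy}‑2,2‑dimethylcyclopentan‑1‑one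
Product: 7 1‑[(1S,4S)‑4‑{[tert‑butyl(dimethyl)silyl]oxy}‑1‑hydroxy‑2,2‑dimethylcyclopentyl]ethan‑1‑one (hydroxyl cis to the silyloxy group), via ethoxyvinyl carbinol 6 (not isolated)
Conditions: ethyl vinyl ether, t‑BuLi, THF, −78 → 0 °C; add 5, −78 °C; then 0.5 M aq. HCl/THF, 0 °C
Reagents that add atoms: ethyl vinyl ether (as 1‑ethoxyvinyllithium) C=COCC; water O
Why: 1,2‑Addition of an acyl‑anion equivalent followed by enol‑ether hydrolysis, in which the small vinyl anion should attack the cyclopentanone face anti to the bulky 4‑silyloxy group (1,3‑induction) and so place the tertiary hydroxyl cis to it (1S), the minor epimer being removable by chromatography.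

**Step 5**
Reactants: 7 1‑[(1S,4S)‑4‑{[tert‑butyl(dimethyl)silyl]oxy}‑1‑hydroxy‑2,2‑dimethylcyclopentyl]ethan‑1‑one
Product: 8 (2S,4S)‑4‑{[tert‑butyl(dimethyl)silyl]oxy}‑2‑hydroxy‑2,6,6‑trimethylcyclohexan‑1‑one
Conditions: Al(Ot‑Bu)3 (20 mol%), toluene, 80 °C; aq. Rochelle salt work‑up
Reagents that add atoms: none
Why: Al(Ot‑Bu)3 exchanges onto the tertiary hydroxyl of 7 and chelates the acetyl carbonyl, holding the two oxygens syn‑periplanar in a five‑membered aluminate, and the ring CH2 arm, which lies perpendicular to the chelate plane, shifts suprafacially from the carbinol carbon to the acetyl carbon (1,2‑acyloin shift) while the old carbinol carbon becomes the ring ketone. The closest known reaction type is the Lewis‑acid α‑ketol ring expansion of 1‑acylcycloalkanols, in particular the D‑homoannulation of 17α‑hydroxy‑20‑keto steroids, where a cyclopentanol flanked by a quaternary carbon and a CH2 group expands by CH2 migration. The six‑membered ring is not closed by a cyclisation but arises by ring enlargement 5 → 6, the acetyl carbon being inserted between the former carbinol carbon and its CH2 neighbour. The new quaternary stereocentre (C2 of 8, C5 of the target) is controlled by the carbinol configuration of 7 through the syn chelate, because in a suprafacial shift the new hydroxyl ends on the ring face of the old one, i.e. cis to the silyloxy group (2S). The step needs regioselectivity (CH2 versus CMe2 migration) and stereochemical fidelity: CH2 migration gives the only product in which the two fully substituted sp3 carbons are separated by the sp2 carbonyl, and the regioisomeric ketol from CMe2 migration is connected to 8 by a syn‑chelated 1,2‑methyl shift that conserves the hydroxyl face, so 8 should be the thermodynamic sink of the chelated manifold. The product ketone has no α‑hydrogen and the silyl ether is γ to it, so neither enolisation nor β‑elimination can erode it.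

**Step 6**
Reactants: 8 (2S,4S)‑4‑{[tert‑butyl(dimethyl)silyl]oxy}‑2‑hydroxy‑2,6,6‑trimethylcyclohexan‑1‑one
Product: 9 (2S,4S)‑4‑{[tert‑butyl(dimethyl)silyl]oxy}‑2,6,6‑trimethyl‑2‑[(trimethylsilyl)oxy]cyclohexan‑1‑one
Conditions: TMSOTf, 2,6‑lutidine, CH2Cl2, −78 → 0 °C
Reagents that add atoms: trimethylsilyl trifluoromethanesulfonate C[Si](C)(C)OS(=O)(=O)C(F)(F)F
Why: Silyl triflate/lutidine silylation of a hindered tertiary α‑ketol hydroxyl removes the acidic proton so that no alkoxide sits next to the carbonyl in the following addition.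

**Step 7**
Reactants: 9 (2S,4S)‑4‑{[tert‑butyl(dimethyl)silyl]oxy}‑2,6,6‑trimethyl‑2‑[(trimethylsilyl)oxy]cyclohexan‑1‑one; 10 (2E)‑3‑methylpent‑2‑en‑4‑yn‑1‑ol
Product: 12 (2E)‑5‑[(1R,2S,4S)‑4‑{[tert‑butyl(dimethyl)silyl]oxy}‑1,2‑dihydroxy‑2,6,6‑trimethylcyclohexyl]‑3‑methylpent‑2‑en‑4‑yn‑1‑ol, via O‑trimethylsilyl adduct 11 (not isolated)
Conditions: 10 (2.2 equiv), n‑BuLi (4.4 equiv), THF, −78 → 0 °C; add 9, −78 °C → rt; aq. NH4Cl; then K2CO3, MeOH, rt
Reagents that add atoms: none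
Why: Acetylide addition to a non‑enolisable ketone, in which the chair with both silyloxy groups equatorial has the axial methyls of C2 and C6 on one face, so the slim acetylide should attack axially from the face of the two oxygens and set the carbinol (C6 of the target) with its OH trans to the neighbouring oxygen, after which methanolysis removes the labile TMS group wherever it resides.

**Step 8**
Reactants: 12 (2E)‑5‑[(1R,2S,4S)‑4‑{[tert‑butyl(dimethyl)silyl]oxy}‑1,2‑dihydroxy‑2,6,6‑trimethylcyclohexyl]‑3‑methylpent‑2‑en‑4‑yn‑1‑ol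
Product: 13 (2E,4E)‑5‑[(1S,2S,4S)‑4‑{[tert‑butyl(dimethyl)silyl]oxy}‑1,2‑dihydroxy‑2,6,6‑trimethylcyclohexyl]‑3‑methylpenta‑2,4‑dien‑1‑ol
Conditions: Red‑Al, THF, 0 °C → rt; aq. Rochelle salt
Reagents that add atoms: none
Why: Alkoxide‑directed trans‑hydroalumination of a tertiary propargylic alcohol gives the E‑alkene (C7=C8) without touching the stereocentres or the secondary silyl ether.

**Step 9**
Reactants: 13 (2E,4E)‑5‑[(1S,2S,4S)‑4‑{[tert‑butyl(dimethyl)silyl]oxy}‑1,2‑dihydroxy‑2,6,6‑trimethylcyclohexyl]‑3‑methylpenta‑2,4‑dien‑1‑ol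
Product: 14 (2E,4E)‑5‑[(1S,2S,4S)‑4‑{[tert‑butyl(dimethyl)silyl]oxy}‑1,2‑dihydroxy‑2,6,6‑trimethylcyclohexyl]‑3‑methylpenta‑2,4‑dienal
Conditions: activated MnO2, CH2Cl2, rt
Reagents that add atoms: none
Why: MnO2 oxidises only the primary allylic alcohol, the tertiary alcohols and the silyl ether being inert.

**Step 10**
Reactants: 15 (3E)‑4‑(2,6,6‑trimethylcyclohex‑2‑en‑1‑yl)but‑3‑en‑2‑one (racemic α‑ionone)
Product: 16 (2E,4E)‑3‑methyl‑5‑(2,6,6‑trimethylcyclohex‑2‑en‑1‑yl)penta‑2,4‑dienenitrile (racemic)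
Conditions: (EtO)2P(O)CH2CN, NaH, THF, 0 °C → rt; chromatography
Reagents that add atoms: diethyl (cyanomethyl)phosphonate CCOP(=O)(CC#N)OCC
Why: Horner–Wadsworth–Emmons olefination of the methyl ketone should give the 2E‑dienenitrile as the major isomer, the minor 2Z isomer being removable by chromatography.

**Step 11**
Reactants: 16 (2E,4E)‑3‑methyl‑5‑(2,6,6‑trimethylcyclohex‑2‑en‑1‑yl)penta‑2,4‑dienenitrile (racemic)
Product: 17 (2E,4E)‑3‑methyl‑5‑(2,6,6‑trimethyl‑4‑oxocyclohex‑2‑en‑1‑yl)penta‑2,4‑dienenitrile (racemic)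
Conditions: Rh2(cap)4 (cat.), t‑BuOOH (70% aq., excess), K2CO3 (0.5 equiv), CH2Cl2, rt
Reagents that add atoms: tert‑butyl hydroperoxide CC(C)(C)OO
Why: Peroxyl‑radical allylic C–H oxidation of the ring CH2 next to the trisubstituted alkene to the enone is the reaction type established for the α‑ionone ring, whose hindered doubly allylic CH is poorly aligned for abstraction.

**Step 12**
Reactants: 17 (2E,4E)‑3‑methyl‑5‑(2,6,6‑trimethyl‑4‑oxocyclohex‑2‑en‑1‑yl)penta‑2,4‑dienenitrile (racemic)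
Product: 18 (2E,4E)‑5‑[(1R,4R)‑4‑hydroxy‑2,6,6‑trimethylcyclohex‑2‑en‑1‑yl]‑3‑methylpenta‑2,4‑dienenitrile
Conditions: RuCl[(R,R)‑TsDPEN](p‑cymene) (cat., enantiomer chosen for the 4R carbinol), HCO2H/Et3N (5:2), CH2Cl2, rt; chromatographic separation of the trans and cis diastereomers
Reagents that add atoms: none
Why: Noyori‑type asymmetric transfer hydrogenation of the ring enone carbonyl (alkenyl versus alkyl differentiation, as with 4‑oxoisophorone‑type enones) should set the carbinol (R) under catalyst control in both enantiomers of 17, so the ring CH centre is resolved by separating the trans (1R,4R) product from its cis (1S,4R) diastereomer.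

**Step 13**
Reactants: 18 (2E,4E)‑5‑[(1R,4R)‑4‑hydroxy‑2,6,6‑trimethylcyclohex‑2‑en‑1‑yl]‑3‑methylpenta‑2,4‑dienenitrile
Product: 19 (2E,4E)‑5‑[(1R,4R)‑4‑{[tert‑butyl(dimethyl)silyl]oxy}‑2,6,6‑trimethylcyclohex‑2‑en‑1‑yl]‑3‑methylpenta‑2,4‑dienenitrile
Conditions: TBSCl, imidazole, DMF, rt
Reagents that add atoms: tert‑butyldimethylsilyl chloride CC(C)(C)[Si](C)(C)Cl
Why: Standard silylation protects the acid‑labile allylic alcohol for the hydride and olefination steps.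

**Step 14**
Reactants: 19 (2E,4E)‑5‑[(1R,4R)‑4‑{[tert‑butyl(dimethyl)silyl]oxy}‑2,6,6‑trimethylcyclohex‑2‑en‑1‑yl]‑3‑methylpenta‑2,4‑dienenitrile
Product: 20 (2E,4E)‑5‑[(1R,4R)‑4‑{[tert‑butyl(dimethyl)silyl]oxy}‑2,6,6‑trimethylcyclohex‑2‑en‑1‑yl]‑3‑methylpenta‑2,4‑dienal
Conditions: DIBAL‑H, CH2Cl2, −78 °C; aq. Rochelle salt
Reagents that add atoms: water O
Why: DIBAL‑H reduction of a conjugated nitrile stops at the N‑aluminoimine, which hydrolyses to the dienal on work‑up.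

**Step 15**
Reactants: 21 (2E,4E,6E)‑2,7‑dimethylocta‑2,4,6‑trienedial
Product: 22 (2E,4E,6E)‑2,7‑dimethylocta‑2,4,6‑triene‑1,8‑diol
Conditions: NaBH4, MeOH/THF, 0 °C
Reagents that add atoms: none
Why: Borohydride 1,2‑reduction of both enal carbonyls leaves the triene geometry intact.

**Step 16**
Reactants: 22 (2E,4E,6E)‑2,7‑dimethylocta‑2,4,6‑triene‑1,8‑diol
Product: 23 (2E,4E,6E)‑1,8‑dibromo‑2,7‑dimethylocta‑2,4,6‑triene
Conditions: PBr3, pyridine (cat.), Et2O, −10 °C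
Reagents that add atoms: phosphorus tribromide BrP(Br)Br
Why: Primary allylic alcohols are converted into the allylic bromides by PBr3 at low temperature without allylic transposition in this symmetric triene.

**Step 17**
Reactants: 23 (2E,4E,6E)‑1,8‑dibromo‑2,7‑dimethylocta‑2,4,6‑triene
Product: 24 tetraethyl [(2E,4E,6E)‑2,7‑dimethylocta‑2,4,6‑triene‑1,8‑diyl]bis(phosphonate)
Conditions: P(OEt)3 (excess), toluene, 110 °C
Reagents that add atoms: triethyl phosphite CCOP(OCC)OCC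
Why: Double Michaelis–Arbuzov reaction of the primary allylic dibromide gives the bis‑phosphonate.

**Step 18**
Reactants: 24 tetraethyl [(2E,4E,6E)‑2,7‑dimethylocta‑2,4,6‑triene‑1,8‑diyl]bis(phosphonate); 20 (2E,4E)‑5‑[(1R,4R)‑4‑{[tert‑butyl(dimethyl)silyl]oxy}‑2,6,6‑trimethylcyclohex‑2‑en‑1‑yl]‑3‑methylpenta‑2,4‑dienal
Product: 25 diethyl {(2E,4E,6E,8E,10E,12E)‑13‑[(1R,4R)‑4‑{[tert‑butyl(dimethyl)silyl]oxy}‑2,6,6‑trimethylcyclohex‑2‑en‑1‑yl]‑2,7,11‑trimethyltrideca‑2,4,6,8,10,12‑hexaen‑1‑yl}phosphonate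
Conditions: 24 (3 equiv), KOt‑Bu (1 equiv relative to 20), THF, −30 °C; add 20, → 0 °C
Reagents that add atoms: none
Why: Horner–Wadsworth–Emmons olefination with the mono‑anion of the allylic bis‑phosphonate, used in excess so that mono‑olefination prevails, should form the E C11'=C12' bond, and unreacted 24 is recoverable.

**Step 19**
Reactants: 25 diethyl {(2E,4E,6E,8E,10E,12E)‑13‑[(1R,4R)‑4‑{[tert‑butyl(dimethyl)silyl]oxy}‑2,6,6‑trimethylcyclohex‑2‑en‑1‑yl]‑2,7,11‑trimethyltrideca‑2,4,6,8,10,12‑hexaen‑1‑yl}phosphonate; 14 (2E,4E)‑5‑[(1S,2S,4S)‑4‑{[tert‑butyl(dimethyl)silyl]oxy}‑1,2‑dihydroxy‑2,6,6‑trimethylcyclohexyl]‑3‑methylpenta‑2,4‑dienal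
Product: 26 (all‑E,3S,5S,6S,3'R,6'R)‑3,3'‑bis{[tert‑butyl(dimethyl)silyl]oxy}‑5,6‑dihydro‑β,ε‑carotene‑5,6‑diol
Conditions: 25 (1.2 equiv), NaHMDS (1.15 equiv), THF, −78 °C; add 14, → rt
Reagents that add atoms: none
Why: Horner–Wadsworth–Emmons olefination of the allylic phosphonate anion with the dienal should form the E C11=C12 bond, and the two tertiary hydroxyls of 14 are far less acidic than the phosphonate and are tolerated.

**Step 20**
Reactants: 26 (all‑E,3S,5S,6S,3'R,6'R)‑3,3'‑bis{[tert‑butyl(dimethyl)silyl]oxy}‑5,6‑dihydro‑β,ε‑carotene‑5,6‑diol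
Product: 27 (all‑E,3S,5S,6S,3'R,6'R)‑5,6‑dihydro‑β,ε‑carotene‑3,3',5,6‑tetrol (CNP0219917.1)
Conditions: TBAF, THF, rt, exclusion of light and air
Reagents that add atoms: none
Why: Fluoride cleaves both secondary silyl ethers under non‑acidic conditions that spare the polyene, the allylic ε‑ring alcohol and the tertiary allylic 5,6‑diol.

## Compound list

1 | 2,2‑dimethylcyclopentan‑1‑one | O=C1CCCC1(C)C | starting material
2 | 5,5‑dimethylcyclopent‑2‑en‑1‑one | O=C1C=CCC1(C)C | intermediate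
3 | (4S)‑2,2‑dimethyl‑4‑(4,4,5,5‑tetramethyl‑1,3,2‑dioxaborolan‑2‑yl)cyclopentan‑1‑one | O=C1C(C)(C)C[C@H](B2OC(C)(C)C(C)(C)O2)C1 | intermediate
4 | (4S)‑4‑hydroxy‑2,2‑dimethylcyclopentan‑1‑one | O=C1C(C)(C)C[C@H](O)C1 | intermediate
5 | (4S)‑4‑{[tert‑butyl(dimethyl)silyl]oxy}‑2,2‑dimethylcyclopentan‑1‑one | O=C1C(C)(C)C[C@H](O[Si](C)(C)C(C)(C)C)C1 | intermediate
6 | (1S,4S)‑4‑{[tert‑butyl(dimethyl)silyl]oxy}‑1‑(1‑ethoxyethenyl)‑2,2‑dimethylcyclopentan‑1‑ol | C=C(OCC)[C@@]1(O)C(C)(C)C[C@H](O[Si](C)(C)C(C)(C)C)C1 | intermediate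
7 | 1‑[(1S,4S)‑4‑{[tert‑butyl(dimethyl)silyl]oxy}‑1‑hydroxy‑2,2‑dimethylcyclopentyl]ethan‑1‑one | CC(=O)[C@@]1(O)C(C)(C)C[C@H](O[Si](C)(C)C(C)(C)C)C1 | intermediate
8 | (2S,4S)‑4‑{[tert‑butyl(dimethyl)silyl]oxy}‑2‑hydroxy‑2,6,6‑trimethylcyclohexan‑1‑one | O=C1C(C)(C)C[C@H](O[Si](C)(C)C(C)(C)C)C[C@]1(C)O | intermediate
9 | (2S,4S)‑4‑{[tert‑butyl(dimethyl)silyl]oxy}‑2,6,6‑trimethyl‑2‑[(trimethylsilyl)oxy]cyclohexan‑1‑one | O=C1C(C)(C)C[C@H](O[Si](C)(C)C(C)(C)C)C[C@]1(C)O[Si](C)(C)C | intermediate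
10 | (2E)‑3‑methylpent‑2‑en‑4‑yn‑1‑ol | OC/C=C(C)/C#C | starting material
11 | (2E)‑5‑[(1R,2S,4S)‑4‑{[tert‑butyl(dimethyl)silyl]oxy}‑1‑hydroxy‑2,6,6‑trimethyl‑2‑[(trimethylsilyl)oxy]cyclohexyl]‑3‑methylpent‑2‑en‑4‑yn‑1‑ol | OC/C=C(C)/C#C[C@]1(O)C(C)(C)C[C@H](O[Si](C)(C)C(C)(C)C)C[C@]1(C)O[Si](C)(C)C | intermediate
12 | (2E)‑5‑[(1R,2S,4S)‑4‑{[tert‑butyl(dimethyl)silyl]oxy}‑1,2‑dihydroxy‑2,6,6‑trimethylcyclohexyl]‑3‑methylpent‑2‑en‑4‑yn‑1‑ol | OC/C=C(C)/C#C[C@]1(O)C(C)(C)C[C@H](O[Si](C)(C)C(C)(C)C)C[C@]1(C)O | intermediate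
13 | (2E,4E)‑5‑[(1S,2S,4S)‑4‑{[tert‑butyl(dimethyl)silyl]oxy}‑1,2‑dihydroxy‑2,6,6‑trimethylcyclohexyl]‑3‑methylpenta‑2,4‑dien‑1‑ol | OC/C=C(C)/C=C/[C@]1(O)C(C)(C)C[C@H](O[Si](C)(C)C(C)(C)C)C[C@]1(C)O | intermediate
14 | (2E,4E)‑5‑[(1S,2S,4S)‑4‑{[tert‑butyl(dimethyl)silyl]oxy}‑1,2‑dihydroxy‑2,6,6‑trimethylcyclohexyl]‑3‑methylpenta‑2,4‑dienal | O=C/C=C(C)/C=C/[C@]1(O)C(C)(C)C[C@H](O[Si](C)(C)C(C)(C)C)C[C@]1(C)O | intermediate
15 | (3E)‑4‑(2,6,6‑trimethylcyclohex‑2‑en‑1‑yl)but‑3‑en‑2‑one (racemic α‑ionone) | CC1=CCCC(C)(C)C1/C=C/C(C)=O | starting material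
16 | (2E,4E)‑3‑methyl‑5‑(2,6,6‑trimethylcyclohex‑2‑en‑1‑yl)penta‑2,4‑dienenitrile (racemic) | CC1=CCCC(C)(C)C1/C=C/C(C)=C/C#N | intermediate
17 | (2E,4E)‑3‑methyl‑5‑(2,6,6‑trimethyl‑4‑oxocyclohex‑2‑en‑1‑yl)penta‑2,4‑dienenitrile (racemic) | CC1=CC(=O)CC(C)(C)C1/C=C/C(C)=C/C#N | intermediate
18 | (2E,4E)‑5‑[(1R,4R)‑4‑hydroxy‑2,6,6‑trimethylcyclohex‑2‑en‑1‑yl]‑3‑methylpenta‑2,4‑dienenitrile | CC1=C[C@H](O)CC(C)(C)[C@H]1/C=C/C(C)=C/C#N | intermediate
19 | (2E,4E)‑5‑[(1R,4R)‑4‑{[tert‑butyl(dimethyl)silyl]oxy}‑2,6,6‑trimethylcyclohex‑2‑en‑1‑yl]‑3‑methylpenta‑2,4‑dienenitrile | CC1=C[C@H](O[Si](C)(C)C(C)(C)C)CC(C)(C)[C@H]1/C=C/C(C)=C/C#N | intermediate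
20 | (2E,4E)‑5‑[(1R,4R)‑4‑{[tert‑butyl(dimethyl)silyl]oxy}‑2,6,6‑trimethylcyclohex‑2‑en‑1‑yl]‑3‑methylpenta‑2,4‑dienal | CC1=C[C@H](O[Si](C)(C)C(C)(C)C)CC(C)(C)[C@H]1/C=C/C(C)=C/C=O | intermediate
21 | (2E,4E,6E)‑2,7‑dimethylocta‑2,4,6‑trienedial | O=C/C(C)=C/C=C/C=C(C)/C=O | starting material
22 | (2E,4E,6E)‑2,7‑dimethylocta‑2,4,6‑triene‑1,8‑diol | OC/C(C)=C/C=C/C=C(C)/CO | intermediate
23 | (2E,4E,6E)‑1,8‑dibromo‑2,7‑dimethylocta‑2,4,6‑triene | BrC/C(C)=C/C=C/C=C(C)/CBr | intermediate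
24 | tetraethyl [(2E,4E,6E)‑2,7‑dimethylocta‑2,4,6‑triene‑1,8‑diyl]bis(phosphonate) | CCOP(=O)(OCC)C/C(C)=C/C=C/C=C(C)/CP(=O)(OCC)OCC | intermediate
25 | diethyl {(2E,4E,6E,8E,10E,12E)‑13‑[(1R,4R)‑4‑{[tert‑butyl(dimethyl)silyl]oxy}‑2,6,6‑trimethylcyclohex‑2‑en‑1‑yl]‑2,7,11‑trimethyltrideca‑2,4,6,8,10,12‑hexaen‑1‑yl}phosphonate | CC1=C[C@H](O[Si](C)(C)C(C)(C)C)CC(C)(C)[C@H]1/C=C/C(C)=C/C=C/C(C)=C/C=C/C=C(C)/CP(=O)(OCC)OCC | intermediate
26 | (all‑E,3S,5S,6S,3'R,6'R)‑3,3'‑bis{[tert‑butyl(dimethyl)silyl]oxy}‑5,6‑dihydro‑β,ε‑carotene‑5,6‑diol | CC1=C[C@H](O[Si](C)(C)C(C)(C)C)CC(C)(C)[C@H]1/C=C/C(C)=C/C=C/C(C)=C/C=C/C=C(C)/C=C/C=C(C)/C=C/[C@]1(O)C(C)(C)C[C@H](O[Si](C)(C)C(C)(C)C)C[C@]1(C)O | intermediate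
27 | (all‑E,3S,5S,6S,3'R,6'R)‑5,6‑dihydro‑β,ε‑carotene‑3,3',5,6‑tetrol (CNP0219917.1) | CC1=C[C@H](O)CC(C)(C)[C@H]1/C=C/C(C)=C/C=C/C(C)=C/C=C/C=C(C)/C=C/C=C(C)/C=C/[C@]1(O)C(C)(C)C[C@H](O)C[C@]1(C)O | target

## Step count and risks

Total step count: 20.
Longest linear sequence: 11 steps (steps 1–9, 19, 20).

**Steps most likely to fail**

1. **Step 5 (key step).** The CMe2 arm may migrate instead of the CH2 arm under kinetic control, or part of the material may react through a non‑chelated transition state that delivers the new hydroxyl to the wrong face. Fallback, from 5 to 9: the ring enlargement is kept but separated from the C–O bond formation. Lewis‑acid‑catalysed diazoalkane homologation of 5 with diazoethane (Sc(OTf)3 cat., toluene, −78 °C; the less substituted α‑carbon migrates) should give (4R)‑4‑{[tert‑butyl(dimethyl)silyl]oxy}‑2,2,6‑trimethylcyclohexan‑1‑one F1 (epimers at the methyl‑bearing carbon, which is planarised next). TMSOTf/Et3N then gives the only possible, tetrasubstituted trimethylsilyl enol ether F2. Rubottom oxidation (m‑CPBA, NaHCO3, CH2Cl2), expected on the face anti to the pseudo‑axial methyl of the gem‑dimethyl group (the face of the silyloxy group), and 1,4‑silyl shift lead directly to 9.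

2. **Step 4.** 1,3‑Induction in a cyclopentanone is modest, so facial selectivity of the carbonyl addition may be poor. Fallback, from 5 to 8: the route no longer depends on one face. The adducts are separated; 7 is processed as planned. The epimeric ketol 1‑[(1R,4S)‑4‑{[tert‑butyl(dimethyl)silyl]oxy}‑1‑hydroxy‑2,2‑dimethylcyclopentyl]ethan‑1‑one F3 is rearranged through the complementary non‑chelated alkoxide manifold (KH, 18‑crown‑6, THF, rt). There the oxygens are anti‑periplanar and the new hydroxyl appears on the face opposite to the old one, which is the known base versus Lewis‑acid stereodivergence of the α‑ketol ring expansion. Both epimers should therefore converge on 8.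

3. **Step 12.** Catalyst control may be incomplete for the mismatched enantiomer of 17, which would erode the enantiopurity of the trans alcohol. Fallback, from 17 to 18: a classical resolution replaces catalyst control. Luche reduction (NaBH4, CeCl3, MeOH, −20 °C) and chromatographic isolation give the racemic trans alcohol rac‑(2E,4E)‑5‑[(1R*,4R*)‑4‑hydroxy‑2,6,6‑trimethylcyclohex‑2‑en‑1‑yl]‑3‑methylpenta‑2,4‑dienenitrile F4. Lipase‑catalysed kinetic resolution by acylation (Pseudomonas lipase, vinyl acetate) is expected to acylate the (4R)‑carbinol to the acetate (1R,4R)‑4‑[(1E,3E)‑4‑cyano‑3‑methylbuta‑1,3‑dien‑1‑yl]‑3,5,5‑trimethylcyclohex‑2‑en‑1‑yl acetate F5. Methanolysis (K2CO3, MeOH) returns 18. If the enzyme prefers the other enantiomer, 18 is the unreacted alcohol.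

## Further compounds

F1 | step 5 | (4R)‑4‑{[tert‑butyl(dimethyl)silyl]oxy}‑2,2,6‑trimethylcyclohexan‑1‑one (epimers at C6) | O=C1C(C)(C)C[C@H](O[Si](C)(C)C(C)(C)C)CC1C
F2 | step 5 | tert‑butyl(dimethyl){[3,5,5‑trimethyl‑4‑(trimethylsilyloxy)cyclohex‑3‑en‑1‑yl]oxy}silane (silyloxy‑bearing carbon as in F1) | CC1=C(O[Si](C)(C)C)C(C)(C)C[C@H](O[Si](C)(C)C(C)(C)C)C1
F3 | step 4 | 1‑[(1R,4S)‑4‑{[tert‑butyl(dimethyl)silyl]oxy}‑1‑hydroxy‑2,2‑dimethylcyclopentyl]ethan‑1‑one | CC(=O)[C@]1(O)C(C)(C)C[C@H](O[Si](C)(C)C(C)(C)C)C1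
F4 | step 12 | rac‑(2E,4E)‑5‑[(1R*,4R*)‑4‑hydroxy‑2,6,6‑trimethylcyclohex‑2‑en‑1‑yl]‑3‑methylpenta‑2,4‑dienenitrile (both enantiomers) | CC1=C[C@H](O)CC(C)(C)[C@H]1/C=C/C(C)=C/C#N.CC1=C[C@@H](O)CC(C)(C)[C@@H]1/C=C/C(C)=C/C#N
F5 | step 12 | (1R,4R)‑4‑[(1E,3E)‑4‑cyano‑3‑methylbuta‑1,3‑dien‑1‑yl]‑3,5,5‑trimethylcyclohex‑2‑en‑1‑yl acetate | CC1=C[C@H](OC(C)=O)CC(C)(C)[C@H]1/C=C/C(C)=C/C#N
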